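**Retrosynthetic overview**

1. Target 13 comes from the (2S)-flavanone tris-MOM ether 12 by acid methanolysis; 12 is an isomer of the achiral aldehyde 11.
2. Key disconnection is C3–C4 of ring C: the formyl C–H of 11 (future C4, on C4a of ring A) is added across the C2=C3 enol ether by enantioselective rhodium-catalysed hydroacylation, which closes ring C, makes the C4 ketone and sets C2.
3. Enabling feature: C2 of ring C carries O1, ring B and only one hydrogen, and O1 sits on C8a next to C4a. C2–C3 can therefore be stored as a 1,1-disubstituted aryl enol ether on O1 whose terminal CH2 (C3) lies within reach of the formyl carbon.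
4. 11 comes from C–O coupling of salicylaldehyde 6 with enol triflate 10 (ring B); 6 from Stille coupling of iodide 3 with geranylstannane 5. Iodination of 2 next to its one free, chelated OH (the OH that becomes O1) fixes the geranyl group at C8.
5. Ring order: rings A and B are bought as arenes (1 and 7); ring C is the only ring made and is closed last, in step 8.

Key step: step 8

Assumption: the sense of induction in step 8 cannot be predicted with certainty; DTBM-SEGPHOS is used as the enantiomer that delivers the (2S) product, and a model substrate would show which one that is.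

**Route**

Step 1
Reactants: 1 2,4,6-trihydroxybenzaldehyde
Product: 2 2-hydroxy-4,6-bis(methoxymethoxy)benzaldehyde
Conditions: MOMCl (2.1 equiv), iPr2NEt, CH2Cl2, 0 °C to rt
Reagents that add atoms: chloromethyl methyl ether, COCCl
Why: Base-mediated O-alkylation (MOM ether formation) should take the unchelated para hydroxyl and one of the two equivalent ortho hydroxyls, while the last ortho hydroxyl, held in a hydrogen bond to the formyl oxygen, should stay free.

Step 2
Reactants: 2 2-hydroxy-4,6-bis(methoxymethoxy)benzaldehyde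
Product: 3 2-hydroxy-3-iodo-4,6-bis(methoxymethoxy)benzaldehyde
Conditions: N-iodosuccinimide (1.0 equiv), DMF, 0 °C to rt, dark
Reagents that add atoms: N-iodosuccinimide, O=C1CCC(=O)N1I
Why: Electrophilic aromatic iodination of 2-hydroxy-4,6-dialkoxy acylbenzenes is known to go next to the free hydroxyl rather than to the carbon between the two ether oxygens, so iodine should enter at C3, the future C8.

Step 3
Reactants: 4 geranyl bromide, (2E)-1-bromo-3,7-dimethylocta-2,6-diene
Product: 5 tributyl[(2E)-3,7-dimethylocta-2,6-dien-1-yl]stannane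
Conditions: Bu3SnH, LiN(iPr)2, THF, 0 °C; then 4, −78 °C to rt
Reagents that add atoms: tributyltin hydride, CCCC[SnH](CCCC)CCCC
Why: SN2 displacement of the primary allylic bromide by the stannyl anion should occur at the unsubstituted terminus and keep the E geometry.

Step 4
Reactants: 3 2-hydroxy-3-iodo-4,6-bis(methoxymethoxy)benzaldehyde; 5 tributyl[(2E)-3,7-dimethylocta-2,6-dien-1-yl]stannane
Product: 6 3-[(2E)-3,7-dimethylocta-2,6-dien-1-yl]-2-hydroxy-4,6-bis(methoxymethoxy)benzaldehyde
Conditions: Pd(PPh3)4 (cat.), LiCl, DMF, 90 °C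
Reagents that add atoms: none
Why: Stille coupling: zerovalent palladium inserts into the aryl–iodine bond, the allyl group is transferred from tin, and reductive elimination at the less substituted allyl terminus should give the linear (E)-geranyl arene; free phenol and aldehyde are tolerated.

Step 5
Reactants: 7 1-(4-hydroxyphenyl)ethan-1-one
Product: 8 1-[4-(methoxymethoxy)phenyl]ethan-1-one
Conditions: MOMCl, iPr2NEt, CH2Cl2, 0 °C to rt
Reagents that add atoms: chloromethyl methyl ether, COCCl
Why: Routine MOM ether formation on an unhindered, acidic phenol.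

Step 6
Reactants: 8 1-[4-(methoxymethoxy)phenyl]ethan-1-one
Product: 10 1-[4-(methoxymethoxy)phenyl]ethenyl trifluoromethanesulfonate, via potassium 1-[4-(methoxymethoxy)phenyl]ethenolate 9 (not isolated)
Conditions: KN(SiMe3)2, THF, −78 °C; then PhNTf2, −78 °C to 0 °C
Reagents that add atoms: N-phenylbis(trifluoromethanesulfonimide), O=S(=O)(N(c1ccccc1)S(=O)(=O)C(F)(F)F)C(F)(F)F
Why: Enol triflate formation by O-sulfonylation of the only possible enolate under non-acidic conditions that spare the MOM ether.

Step 7
Reactants: 6 3-[(2E)-3,7-dimethylocta-2,6-dien-1-yl]-2-hydroxy-4,6-bis(methoxymethoxy)benzaldehyde; 10 1-[4-(methoxymethoxy)phenyl]ethenyl trifluoromethanesulfonate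
Product: 11 3-[(2E)-3,7-dimethylocta-2,6-dien-1-yl]-4,6-bis(methoxymethoxy)-2-({1-[4-(methoxymethoxy)phenyl]ethenyl}oxy)benzaldehyde
Conditions: Pd2(dba)3 (cat.), 2-di-tert-butylphosphino-2',4',6'-triisopropylbiphenyl, K3PO4, toluene, 80 °C; work-up on Et3N-deactivated silica
Reagents that add atoms: none
Why: Buchwald–Hartwig-type C–O coupling of an alkenyl triflate with a phenol: oxidative addition of zerovalent palladium into the vinyl C–O bond, phenoxide exchange and C–O reductive elimination, which the bulky biaryl phosphine should enforce even for this doubly ortho-substituted phenoxide.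

Step 8
Reactants: 11 3-[(2E)-3,7-dimethylocta-2,6-dien-1-yl]-4,6-bis(methoxymethoxy)-2-({1-[4-(methoxymethoxy)phenyl]ethenyl}oxy)benzaldehyde
Product: 12 (2S)-8-[(2E)-3,7-dimethylocta-2,6-dien-1-yl]-5,7-bis(methoxymethoxy)-2-[4-(methoxymethoxy)phenyl]-2,3-dihydro-4H-chromen-4-one
Conditions: [Rh(cod)Cl]2 (2.5 mol %), DTBM-SEGPHOS (5 mol %), Na[B(3,5-(CF3)2C6H3)4] (5 mol %), 1,4-dioxane, 60 °C
Reagents that add atoms: none
Why: Proposed new method: intramolecular alkene hydroacylation in which the alkene is an aryl enol ether tethered through the ring oxygen has not been shown; the expected course is oxidative addition of the formyl C–H bond of 11 to the cationic monovalent rhodium bisphosphine complex to give an acyl rhodium hydride (trivalent rhodium) chelated by C2=C3, insertion of this 1,1-disubstituted alkene into Rh–H with hydrogen going to C2 and rhodium to the terminal carbon C3, and C–C reductive elimination from the seven-membered acyl alkyl rhodacycle, which forms C3–C4. The closest known reaction type is the rhodium-catalysed enantioselective endo hydroacylation of ortho-allylbenzaldehydes with 2-substituted allyl groups to 3-substituted tetralones, and of 2-(1-substituted vinyl)benzaldehydes to 3-substituted indanones, from which 11 differs only in that O1 takes the place of the benzylic CH2. Ring C is closed in the 6-endo mode (both alkene carbons end up in the ring), and the C4 ketone arises at the right oxidation level without any redox reagent because 12 is an isomer of 11. The only new stereocenter, C2, is set in the hydride insertion by the chiral bisphosphine, which selects the enantioface of the enol ether (catalyst control, ligand antipode chosen so that 2S results). The step needs 6-endo over 5-exo closure, secured by the 1,1-disubstitution that disfavours rhodium at the fully substituted C2; hydroacylation over decarbonylation, secured by alkene chelation and the bulky electron-rich ligand; and chemoselectivity over the two trisubstituted geranyl alkenes, which bind and insert far more slowly than the terminal enol ether.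

Step 9
Reactants: 12 (2S)-8-[(2E)-3,7-dimethylocta-2,6-dien-1-yl]-5,7-bis(methoxymethoxy)-2-[4-(methoxymethoxy)phenyl]-2,3-dihydro-4H-chromen-4-one
Product: 13 sophoraflavanone A, (2S)-8-[(2E)-3,7-dimethylocta-2,6-dien-1-yl]-5,7-dihydroxy-2-(4-hydroxyphenyl)-2,3-dihydro-4H-chromen-4-one
Conditions: conc. aq. HCl (excess), MeOH, 45 °C
Reagents that add atoms: none
Why: Acid-catalysed methanolysis of the three MOM acetals should leave C2 untouched, since flavanone racemisation runs through base-induced ring opening to the chalcone, and the moderate temperature should keep the geranyl chain from adding the C7 hydroxyl.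

**Compound list**

1 | 2,4,6-trihydroxybenzaldehyde | O=Cc1c(O)cc(O)cc1O | starting material
2 | 2-hydroxy-4,6-bis(methoxymethoxy)benzaldehyde | O=Cc1c(O)cc(OCOC)cc1OCOC | intermediate
3 | 2-hydroxy-3-iodo-4,6-bis(methoxymethoxy)benzaldehyde | O=Cc1c(O)c(I)c(OCOC)cc1OCOC | intermediate
4 | geranyl bromide, (2E)-1-bromo-3,7-dimethylocta-2,6-diene | CC(C)=CCC/C(C)=C/CBr | starting material
5 | tributyl[(2E)-3,7-dimethylocta-2,6-dien-1-yl]stannane | CC(C)=CCC/C(C)=C/C[Sn](CCCC)(CCCC)CCCC | intermediate
6 | 3-[(2E)-3,7-dimethylocta-2,6-dien-1-yl]-2-hydroxy-4,6-bis(methoxymethoxy)benzaldehyde | CC(C)=CCC/C(C)=C/Cc1c(O)c(C=O)c(OCOC)cc1OCOC | intermediate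
7 | 1-(4-hydroxyphenyl)ethan-1-one | CC(=O)c1ccc(O)cc1 | starting material
8 | 1-[4-(methoxymethoxy)phenyl]ethan-1-one | CC(=O)c1ccc(OCOC)cc1 | intermediate
9 | potassium 1-[4-(methoxymethoxy)phenyl]ethenolate | [K+].[O-]C(=C)c1ccc(OCOC)cc1 | intermediate (not isolated)
10 | 1-[4-(methoxymethoxy)phenyl]ethenyl trifluoromethanesulfonate | C=C(OS(=O)(=O)C(F)(F)F)c1ccc(OCOC)cc1 | intermediate
11 | 3-[(2E)-3,7-dimethylocta-2,6-dien-1-yl]-4,6-bis(methoxymethoxy)-2-({1-[4-(methoxymethoxy)phenyl]ethenyl}oxy)benzaldehyde | CC(C)=CCC/C(C)=C/Cc1c(OC(=C)c2ccc(OCOC)cc2)c(C=O)c(OCOC)cc1OCOC | intermediate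
12 | (2S)-8-[(2E)-3,7-dimethylocta-2,6-dien-1-yl]-5,7-bis(methoxymethoxy)-2-[4-(methoxymethoxy)phenyl]-2,3-dihydro-4H-chromen-4-one | CC(C)=CCC/C(C)=C/Cc1c(OCOC)cc(OCOC)c2c1O[C@H](c1ccc(OCOC)cc1)CC2=O | intermediate
13 | sophoraflavanone A, (2S)-8-[(2E)-3,7-dimethylocta-2,6-dien-1-yl]-5,7-dihydroxy-2-(4-hydroxyphenyl)-2,3-dihydro-4H-chromen-4-one | CC(C)=CCC/C(C)=C/Cc1c(O)cc(O)c2c1O[C@H](c1ccc(O)cc1)CC2=O | target

**Step count**

Total steps: 9. Longest linear sequence: 6 (steps 1, 2, 4, 7, 8, 9).

**Steps most likely to fail**

Step 8. What may go wrong: decarbonylation of the acyl rhodium hydride, slow C–H activation of the doubly ortho-substituted aldehyde, or poor facial selectivity in the hydride insertion. The fallback uses known chemistry, still closes ring C at C3–C4, and brings C2 in already resolved; it sets out from 8 and 6 and comes back to the route at 12. Ketone 8 is brominated (PhNMe3Br3, THF, 0 °C) to 2-bromo-1-[4-(methoxymethoxy)phenyl]ethan-1-one F1. Corey–Bakshi–Shibata reduction ((S)-2-methyl-CBS-oxazaborolidine, BH3·SMe2, THF) should give (1S)-2-bromo-1-[4-(methoxymethoxy)phenyl]ethan-1-ol F2. Mitsunobu etherification of phenol 6 with F2 (PPh3, diisopropyl azodicarboxylate, toluene, 0 °C) should proceed with inversion to 2-{(1R)-2-bromo-1-[4-(methoxymethoxy)phenyl]ethoxy}-3-[(2E)-3,7-dimethylocta-2,6-dien-1-yl]-4,6-bis(methoxymethoxy)benzaldehyde F3. Carbene-catalysed intramolecular acylation of the primary bromide (3-benzyl-5-(2-hydroxyethyl)-4-methylthiazolium chloride, Cs2CO3, dioxane, 60 °C) then forms C3–C4 by SN2 attack of the acyl anion equivalent, the known way from 2-(2-haloethoxy)benzaldehydes to chroman-4-ones, and gives 12 without touching C2. The descriptor changes from R in F3 to S in 12 only because CH2Br outranks the aryl group while ring carbon C3 does not.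

Step 7. What may go wrong: slow C–O reductive elimination from the hindered, chelating phenoxide, and base-induced loss of triflic acid from 10 to the alkyne. The fallback builds the enol ether by carbonyl methylenation instead of C–O coupling; it sets out from 6 and comes back at 11. Esterification of 6 with 4-(methoxymethoxy)benzoic acid (EDC·HCl, DMAP, CH2Cl2) should give 2-[(2E)-3,7-dimethylocta-2,6-dien-1-yl]-6-formyl-3,5-bis(methoxymethoxy)phenyl 4-(methoxymethoxy)benzoate F4. The formyl group is masked (HC(OMe)3, cat. pyridinium tosylate, MeOH, rt) as 2-(dimethoxymethyl)-6-[(2E)-3,7-dimethylocta-2,6-dien-1-yl]-3,5-bis(methoxymethoxy)phenyl 4-(methoxymethoxy)benzoate F5. Ester methylenation with Cp2TiMe2 (toluene, 70 °C) should give 2-(dimethoxymethyl)-4-[(2E)-3,7-dimethylocta-2,6-dien-1-yl]-1,5-bis(methoxymethoxy)-3-({1-[4-(methoxymethoxy)phenyl]ethenyl}oxy)benzene F6. The very labile acetal of the electron-rich aldehyde is then hydrolysed selectively (cat. pyridinium tosylate, aqueous acetone, 0 °C) to 11.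

Step 4. What may go wrong: allyl transposition and E/Z scrambling through the π-allyl palladium intermediate, giving branched or Z material. The fallback avoids palladium; it sets out from 1 and 4 and comes back at 6. Direct C-alkylation of 1 with geranyl bromide 4 in cold aqueous KOH (the classical C-prenylation conditions for acylphloroglucinols) should give 3-[(2E)-3,7-dimethylocta-2,6-dien-1-yl]-2,4,6-trihydroxybenzaldehyde F7, a single constitution by the symmetry of 1. MOMCl (2.1 equiv) with iPr2NEt should then etherify the unchelated 4-OH and the less hindered chelated 6-OH, leaving the hindered, chelated 2-OH free, which is 6.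

**Further compounds**

F1 | step 8 | 2-bromo-1-[4-(methoxymethoxy)phenyl]ethan-1-one | O=C(CBr)c1ccc(OCOC)cc1
F2 | step 8 | (1S)-2-bromo-1-[4-(methoxymethoxy)phenyl]ethan-1-ol | O[C@@H](c1ccc(OCOC)cc1)CBr
F3 | step 8 | 2-{(1R)-2-bromo-1-[4-(methoxymethoxy)phenyl]ethoxy}-3-[(2E)-3,7-dimethylocta-2,6-dien-1-yl]-4,6-bis(methoxymethoxy)benzaldehyde | CC(C)=CCC/C(C)=C/Cc1c(O[C@H](c2ccc(OCOC)cc2)CBr)c(C=O)c(OCOC)cc1OCOC
F4 | step 7 | 2-[(2E)-3,7-dimethylocta-2,6-dien-1-yl]-6-formyl-3,5-bis(methoxymethoxy)phenyl 4-(methoxymethoxy)benzoate | CC(C)=CCC/C(C)=C/Cc1c(OC(=O)c2ccc(OCOC)cc2)c(C=O)c(OCOC)cc1OCOC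
F5 | step 7 | 2-(dimethoxymethyl)-6-[(2E)-3,7-dimethylocta-2,6-dien-1-yl]-3,5-bis(methoxymethoxy)phenyl 4-(methoxymethoxy)benzoate | CC(C)=CCC/C(C)=C/Cc1c(OC(=O)c2ccc(OCOC)cc2)c(C(OC)OC)c(OCOC)cc1OCOC
F6 | step 7 | 2-(dimethoxymethyl)-4-[(2E)-3,7-dimethylocta-2,6-dien-1-yl]-1,5-bis(methoxymethoxy)-3-({1-[4-(methoxymethoxy)phenyl]ethenyl}oxy)benzene | CC(C)=CCC/C(C)=C/Cc1c(OC(=C)c2ccc(OCOC)cc2)c(C(OC)OC)c(OCOC)cc1OCOC
F7 | step 4 | 3-[(2E)-3,7-dimethylocta-2,6-dien-1-yl]-2,4,6-trihydroxybenzaldehyde | CC(C)=CCC/C(C)=C/Cc1c(O)cc(O)c(C=O)c1O
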